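**Assumption:** the SMILES is taken as authoritative. It is the all-trans isolariciresinol skeleton, (1R,2S,3S) in aryltetralin numbering, which is (6S,7S,8R) in tetrahydronaphthalen-2-ol numbering. Compounds 1, 3, 6, 8 and the chiral diene ligand are treated as commercial.

## Retrosynthetic overview

1. The usual Friedel–Crafts / quinone-methide closure of the C1–aryl bond from a dibenzylbutane is deliberately not used.
2. Key step: the only ring formed (the cyclohexane) is closed last at the C2–C3 (lignan 8–8′) bond by intramolecular oxidative coupling of a diester bis-enolate.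
3. C1 (the diarylmethine) is the single seed stereocentre, set by Rh/chiral-diene asymmetric 1,4-arylation of an o-substituted cinnamate. C2 and C3 are then relayed from C1 by base equilibration to the all-trans diester.
4. The bis-ester precursor comes from 6-bromo-O-benzylvanillin: reductive Knoevenagel builds the C4–C3 arm, Heck builds the C1–C2 arm.
5. End game: LiAlH4 reduction of both esters, then hydrogenolysis of both benzyl ethers.

## Route

**Step 1**
Reactants: 1, 4-(benzyloxy)-3-methoxybenzaldehyde (O-benzylvanillin)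
Product: 2, 4-(benzyloxy)-2-bromo-5-methoxybenzaldehyde
Conditions: Br2 (1.1 equiv), NaOAc, AcOH, rt
Reagents that add atoms: bromine, BrBr
Why: Electrophilic aromatic bromination; with the phenol capped, substitution goes para to OMe and ortho to CHO, as in veratraldehyde.

**Step 2**
Reactants: 2; 3, Meldrum's acid
Product: 4, 3-[4-(benzyloxy)-2-bromo-5-methoxyphenyl]propanoic acid
Conditions: HCO2H/Et3N (5:2), 95–100 °C
Reagents that add atoms: Meldrum's acid (3), CC1(C)OC(=O)CC(=O)O1
Why: One-pot Knoevenagel condensation, formate transfer reduction of the alkylidene (formate gives hydride only), then ring opening and decarboxylation to leave the CH2–CO2H unit; ArBr and OBn are inert because no Pd/H2 is present.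

**Step 3**
Reactants: 4
Product: 5, tert-butyl 3-[4-(benzyloxy)-2-bromo-5-methoxyphenyl]propanoate
Conditions: Boc2O, DMAP (cat.), t-BuOH, 40 °C
Reagents that add atoms: di-tert-butyl dicarbonate (Boc2O), CC(C)(C)OC(=O)OC(=O)OC(C)(C)C; tert-butanol, CC(C)(C)O
Why: Mixed-anhydride tert-butyl esterification, in which the tert-butoxy group comes from the Boc2O-derived tert-butoxide and/or the solvent; the tert-butyl ester survives the later aqueous base and gives a clean lithium enolate.

**Step 4**
Reactants: 5; 6, tert-butyl acrylate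
Product: 7, tert-butyl (E)-3-[5-(benzyloxy)-2-(3-tert-butoxy-3-oxopropyl)-4-methoxyphenyl]prop-2-enoate
Conditions: Pd2(dba)3 (1.5 mol%), [HP(t-Bu)3]BF4 (6 mol%), Cy2NMe, dioxane, 80 °C
Reagents that add atoms: tert-butyl acrylate (6), C=CC(=O)OC(C)(C)C
Why: Mizoroki–Heck reaction; the bulky electron-rich phosphine handles the electron-rich ortho-substituted aryl bromide, and syn-insertion/β-hydride elimination gives the E-enoate.

**Step 5**
Reactants: 7; 8, [4-(benzyloxy)-3-methoxyphenyl]boronic acid (2.5 equiv)
Product: 9, tert-butyl (3R)-3-[4-(benzyloxy)-3-methoxyphenyl]-3-[5-(benzyloxy)-2-(3-tert-butoxy-3-oxopropyl)-4-methoxyphenyl]propanoate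
Conditions: [RhCl(C2H4)2]2 (2.5 mol%), (S,S)-Ph-bod* (5.5 mol%), aq. KOH (0.5 equiv), dioxane/H2O 10:1, 50 °C
Reagents that add atoms: [4-(benzyloxy)-3-methoxyphenyl]boronic acid (8), COc1cc(B(O)O)ccc1OCc1ccccc1
Why: Hayashi–Miyaura asymmetric 1,4-addition; aryl-Rh(diene) adds to one enantioface of the E-enoate and sets C1 as R, and the Rh enolate is then protonated by the aqueous medium. The (S,S)-ligand is chosen by analogy with its sense on enones, so the sense must be confirmed on the first run and the (R,R)-ligand used if it is reversed.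

**Step 6**
Reactants: 9
Product: 10, di-tert-butyl (1R)-7-(benzyloxy)-1-[4-(benzyloxy)-3-methoxyphenyl]-6-methoxy-1,2,3,4-tetrahydronaphthalene-2,3-dicarboxylate (mixture of C2/C3 diastereomers)
Conditions: LDA (2.3 equiv), THF, −78 °C; then CuCl2 (2.5 equiv) in DMF, −78 → 0 °C, 0.01 M
Reagents that add atoms: none
Why: Intramolecular oxidative coupling of a bis(lithium ester enolate) (Rathke-type Cu(II) enolate coupling, known in ring-closing form to give cycloalkane-1,2-diesters). One-electron oxidation gives an α-ester radical that is captured by the tethered enolate in a 6-membered closure. C1 is not deprotonated or oxidised, so its configuration is kept. This substrate class is untested.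

**Step 7**
Reactants: 10
Product: 11, di-tert-butyl (1R,2S,3S)-7-(benzyloxy)-1-[4-(benzyloxy)-3-methoxyphenyl]-6-methoxy-1,2,3,4-tetrahydronaphthalene-2,3-dicarboxylate
Conditions: KOt-Bu (0.5 equiv), t-BuOH/THF, 50 °C; crystallise
Reagents that add atoms: none
Why: Thermodynamic epimerisation through the ester enolates; C2 and C3 (both α to esters) equilibrate to the all-trans, all-equatorial isomer relative to the fixed, non-acidic C1. tert-Butoxide with tert-butyl esters avoids transesterification.

**Step 8**
Reactants: 11
Product: 12, [(1R,2S,3S)-7-(benzyloxy)-1-[4-(benzyloxy)-3-methoxyphenyl]-6-methoxy-1,2,3,4-tetrahydronaphthalene-2,3-diyl]dimethanol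
Conditions: LiAlH4, THF, 0 °C → reflux
Reagents that add atoms: none
Why: Hydride reduction of both esters to primary alcohols; no stereocentre is α to a carbonyl afterwards, so the configuration is locked.

**Step 9**
Reactants: 12
Product: 13, (6S,7S,8R)-8-(4-hydroxy-3-methoxyphenyl)-6,7-bis(hydroxymethyl)-3-methoxy-5,6,7,8-tetrahydronaphthalen-2-ol (target)
Conditions: H2 (1 atm), 10% Pd/C, EtOAc/MeOH, rt
Reagents that add atoms: none
Why: Hydrogenolysis of the two aryl benzyl ethers; the ring C–C and C–H bonds and the primary alcohols are untouched.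

## Compound list

1 | 4-(benzyloxy)-3-methoxybenzaldehyde | COc1cc(C=O)ccc1OCc1ccccc1 | starting material
2 | 4-(benzyloxy)-2-bromo-5-methoxybenzaldehyde | COc1cc(C=O)c(Br)cc1OCc1ccccc1 | intermediate
3 | Meldrum's acid | CC1(C)OC(=O)CC(=O)O1 | starting material
4 | 3-[4-(benzyloxy)-2-bromo-5-methoxyphenyl]propanoic acid | COc1cc(CCC(=O)O)c(Br)cc1OCc1ccccc1 | intermediate
5 | tert-butyl 3-[4-(benzyloxy)-2-bromo-5-methoxyphenyl]propanoate | COc1cc(CCC(=O)OC(C)(C)C)c(Br)cc1OCc1ccccc1 | intermediate
6 | tert-butyl acrylate | C=CC(=O)OC(C)(C)C | starting material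
7 | tert-butyl (E)-3-[5-(benzyloxy)-2-(3-tert-butoxy-3-oxopropyl)-4-methoxyphenyl]prop-2-enoate | COc1cc(CCC(=O)OC(C)(C)C)c(/C=C/C(=O)OC(C)(C)C)cc1OCc1ccccc1 | intermediate
8 | [4-(benzyloxy)-3-methoxyphenyl]boronic acid | COc1cc(B(O)O)ccc1OCc1ccccc1 | starting material
9 | tert-butyl (3R)-3-[4-(benzyloxy)-3-methoxyphenyl]-3-[5-(benzyloxy)-2-(3-tert-butoxy-3-oxopropyl)-4-methoxyphenyl]propanoate | COc1cc([C@@H](CC(=O)OC(C)(C)C)c2cc(OCc3ccccc3)c(OC)cc2CCC(=O)OC(C)(C)C)ccc1OCc1ccccc1 | intermediate
10 | di-tert-butyl (1R)-7-(benzyloxy)-1-[4-(benzyloxy)-3-methoxyphenyl]-6-methoxy-1,2,3,4-tetrahydronaphthalene-2,3-dicarboxylate, C2/C3 mixture | COc1cc([C@@H]2c3cc(OCc4ccccc4)c(OC)cc3CC(C(=O)OC(C)(C)C)C2C(=O)OC(C)(C)C)ccc1OCc1ccccc1 | intermediate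
11 | di-tert-butyl (1R,2S,3S)-7-(benzyloxy)-1-[4-(benzyloxy)-3-methoxyphenyl]-6-methoxy-1,2,3,4-tetrahydronaphthalene-2,3-dicarboxylate | COc1cc([C@@H]2c3cc(OCc4ccccc4)c(OC)cc3C[C@H](C(=O)OC(C)(C)C)[C@H]2C(=O)OC(C)(C)C)ccc1OCc1ccccc1 | intermediate
12 | [(1R,2S,3S)-7-(benzyloxy)-1-[4-(benzyloxy)-3-methoxyphenyl]-6-methoxy-1,2,3,4-tetrahydronaphthalene-2,3-diyl]dimethanol | COc1cc([C@@H]2c3cc(OCc4ccccc4)c(OC)cc3C[C@H](CO)[C@H]2CO)ccc1OCc1ccccc1 | intermediate
13 | (6S,7S,8R)-8-(4-hydroxy-3-methoxyphenyl)-6,7-bis(hydroxymethyl)-3-methoxy-5,6,7,8-tetrahydronaphthalen-2-ol | COc1cc([C@@H]2c3cc(O)c(OC)cc3C[C@H](CO)[C@H]2CO)ccc1O | target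

## Summary

Total steps: 9. Longest linear sequence: 9 (from 1).

Steps most likely to fail:

1. **Step 6, ring-closing oxidative enolate coupling** (risks: oligomers, α-halogenation, low yield). Fallback: close the same C2–C3 bond by a Stork-type intramolecular epoxide opening. The C4–C3 arm is carried as an o-allyl group instead of the propanoate (from the aldehyde of 2 via the benzyl bromide and a vinyl cuprate) and converted to the enantiopure terminal epoxide. The C2 ester enolate then attacks the internal epoxide carbon (6-exo), giving C3–CH2OH directly with inversion; the resulting lactone/ester is reduced with LiAlH4.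

2. **Step 5, Rh asymmetric arylation of an electron-rich, ortho-substituted cinnamate** (risks: low conversion, low ee, uncertain facial sense). Fallback: auxiliary control. Run the Heck with N-acryloyl-4-phenyloxazolidin-2-one and add the aryl group as ArMgBr/CuBr·SMe2 (predictable Evans-type conjugate addition). The imide then acts as one enolate partner in the ring closure and is removed reductively.

3. **Step 7, thermodynamic relay of C2/C3** (risk: the equilibrium may not favour all-trans strongly enough). Fallback: kinetic auxiliary control. Carry both arms as chiral N-acyl oxazolidinones and run the intramolecular Ti/Cu-mediated bis-imide enolate coupling, which is trans-selective with the auxiliaries fixing absolute configuration. LiBH4 cleavage then gives diol 12 directly.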